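## Retrosynthetic overview

1. Guangsangon K ⇒ (global MOM removal) ⇒ open ring C at O1–C2 and C3–OH. Both C–O bonds and both ring C stereocentres come from one asymmetric oxidative cyclisation of a free 2'-hydroxychalcone that hangs on the finished cyclohexene.
2. That chalcone ⇒ Claisen–Schmidt cut ⇒ 4-O-MOM-resacetophenone + a cyclohexenyl benzaldehyde.
3. Cyclohexene ⇒ retro-Diels–Alder (exo, chiral borate) ⇒ 2'-hydroxychalcone dienophile + dehydroprenyl benzaldehyde diene.
4. Both partners ⇒ the same two MOM-protected blocks, made from 2,4-dihydroxybenzaldehyde and 2,4-dihydroxyacetophenone. The C5 diene unit comes from prenal by C3-lithiation and dehydration.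
5. Ring order: aromatic rings bought, cyclohexene ring first, pyranone ring C last.

Each of the two chiral promoters (VANOL borate; pipecolic-acid-derived N,N'-dioxide/Sc(OTf)3) is defined as the antipode that gives the drawn facial sense; both ligands exist in both mirror-image forms, and a pilot run (CD, comparison with natural material) shows which to use.

## Route

Step 1
Reactants: 1 2,4-dihydroxyacetophenone
Product: 2 1-[2-hydroxy-4-(methoxymethoxy)phenyl]ethanone
Conditions: MOMCl (1.1 equiv), K2CO3 (1.5 equiv), acetone, 0 °C → rt, 4 h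
Reagents that add atoms: chloromethyl methyl ether (MOMCl), COCCl
Why: Williamson-type MOM ether formation; the 2-OH is hydrogen-bonded to the ketone and much less nucleophilic, so one equivalent of MOMCl caps only the 4-OH.

Step 2
Reactants: 3 2,4-dihydroxybenzaldehyde
Product: 4 2,4-bis(methoxymethoxy)benzaldehyde
Conditions: MOMCl (2.6 equiv), K2CO3 (4 equiv), acetone, reflux, 6 h
Reagents that add atoms: chloromethyl methyl ether (MOMCl), COCCl
Why: The same MOM ether formation, forced with excess reagent at reflux so that the chelated 2-OH is capped too; 4 then serves both halves of the molecule.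

Step 3
Reactants: 2 1-[2-hydroxy-4-(methoxymethoxy)phenyl]ethanone; 4 2,4-bis(methoxymethoxy)benzaldehyde
Product: 5 (E)-3-[2,4-bis(methoxymethoxy)phenyl]-1-[2-hydroxy-4-(methoxymethoxy)phenyl]prop-2-en-1-one
Conditions: KOH (50% aq), EtOH, rt, 36 h
Reagents that add atoms: none
Why: Claisen–Schmidt aldol condensation; E1cB loss of water gives only the conjugated E-enone, and MOM ethers are inert to hydroxide.

Step 4
Reactants: 4 2,4-bis(methoxymethoxy)benzaldehyde; 6 3-methylbut-2-enal (prenal)
Product: 10 3-(1-hydroxy-3-methylbut-2-en-1-yl)-2,4-bis(methoxymethoxy)benzaldehyde (racemic carbinol), via lithium amino alkoxide 7 (not isolated), via 3-lithio amino alkoxide 8 (not isolated), via dilithium dialkoxide 9 (not isolated)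
Conditions: 1-methylpiperazine (1.2 equiv), n-BuLi (1.15 equiv), THF, −20 °C; add 4; n-BuLi (1.3 equiv), −20 → 0 °C, 2 h; 6 (1.6 equiv), −78 → −20 °C; H2O
Reagents that add atoms: none
Why: Directed ortho-metalation with in-situ aldehyde masking (Comins α-amino alkoxide): the aldehyde is hidden as 7, the C3–H between two OMOM groups is the most acidic and doubly coordinated site, and aryllithium 8 adds 1,2 to prenal; the new carbinol centre is racemic and is erased in step 5.

Step 5
Reactants: 10 3-(1-hydroxy-3-methylbut-2-en-1-yl)-2,4-bis(methoxymethoxy)benzaldehyde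
Product: 12 2,4-bis(methoxymethoxy)-3-[(1E)-3-methylbuta-1,3-dien-1-yl]benzaldehyde, via allylic mesylate 11 (not isolated)
Conditions: MsCl (1.3 equiv), Et3N (4 equiv), CH2Cl2, −10 °C → rt, 3 h; use at once
Reagents that add atoms: none
Why: Mesylation followed by 1,4-elimination of a doubly activated (benzylic and allylic) mesylate; loss of a methyl proton gives the conjugated diene, E at the styrenyl bond for steric reasons, and the basic medium protects the MOM ethers and prevents chromene formation.

Step 6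
Reactants: 5 (E)-3-[2,4-bis(methoxymethoxy)phenyl]-1-[2-hydroxy-4-(methoxymethoxy)phenyl]prop-2-en-1-one; 12 2,4-bis(methoxymethoxy)-3-[(1E)-3-methylbuta-1,3-dien-1-yl]benzaldehyde
Product: 15 3-{(1R,5S,6R)-5-[2,4-bis(methoxymethoxy)phenyl]-6-[2-hydroxy-4-(methoxymethoxy)benzoyl]-3-methylcyclohex-2-en-1-yl}-2,4-bis(methoxymethoxy)benzaldehyde (all-trans exo adduct), via dienophile borate chelate 13 (not isolated), via cycloadduct borate chelate 14 (not isolated)
Conditions: the VANOL antipode that gives 15, BH3·THF, AcOH (1.2 equiv each), THF, rt, 1 h, then vacuum; 5 (1.0 equiv), PhCF3, 4 Å MS, rt, 1 h; 12 (1.4 equiv), rt, 48 h; H2O/MeOH work-up; exo/endo separation on SiO2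
Reagents that add atoms: none
Why: Boron-chelate-promoted asymmetric Diels–Alder reaction, established for 2'-hydroxychalcones and dehydroprenyl arenes: binding of the 2'-phenolate and carbonyl of 5 to the VANOL borate lowers the enone LUMO and blocks one face, the diene CH2 terminus bonds to Cβ (ortho/para rule), the E-enone fixes 4'',5''-trans, the exo transition state gives 3'',4''-trans, and the ligand sets the absolute sense (3''R,4''R,5''S).

Step 7
Reactants: 15 all-trans cyclohexenyl benzaldehyde; 2 1-[2-hydroxy-4-(methoxymethoxy)phenyl]ethanone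
Product: 16 (E)-3-(3-{(1R,5S,6R)-5-[2,4-bis(methoxymethoxy)phenyl]-6-[2-hydroxy-4-(methoxymethoxy)benzoyl]-3-methylcyclohex-2-en-1-yl}-2,4-bis(methoxymethoxy)phenyl)-1-[2-hydroxy-4-(methoxymethoxy)phenyl]prop-2-en-1-one
Conditions: KOH (50% aq), EtOH/THF 3:1, rt, 36 h
Reagents that add atoms: none
Why: Claisen–Schmidt aldol condensation of the only methyl ketone with the only aldehyde gives the E-enone; the hindered ring ketone is a spectator, and its α-centre already has the thermodynamically preferred all-trans arrangement, so base cannot scramble it.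

Step 8
Reactants: 16 cyclohexenyl 2'-hydroxychalcone
Product: 18 (2R,3R)-2-(3-{(1R,5S,6R)-5-[2,4-bis(methoxymethoxy)phenyl]-6-[2-hydroxy-4-(methoxymethoxy)benzoyl]-3-methylcyclohex-2-en-1-yl}-2,4-bis(methoxymethoxy)phenyl)-3-hydroxy-7-(methoxymethoxy)-2,3-dihydro-4H-chromen-4-one, via epoxychalcone 17 (not isolated)
Conditions: Sc(OTf)3 (15 mol%), N,N'-dioxide ligand PiPr2 [C2-symmetric 1,1'-(propane-1,3-diyl)bis{N-(2,6-diisopropylphenyl)piperidine-2-carboxamide} 1,1'-dioxide, 16 mol%, antipode giving the (2R,3R) ring C], 30% aq H2O2 (3 equiv), THF (0.03 M), 30 °C, 24 h, dark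
Reagents that add atoms: hydrogen peroxide, OO
Why: Proposed new method: a catalytic asymmetric Algar–Flynn–Oyamada cyclisation in which one chiral Lewis acid mediates both C–O bond formations; the tetradentate N,N'-dioxide leaves two cis sites on scandium, the free 2'-OH/C=O pair of 16 fills them and locks the enone s-cis under one 2,6-diisopropylanilide wall, H2O2 held by the amide N–H adds to Cβ from the open face (Weitz–Scheffer addition) and the scandium enolate closes on the O–O bond to give the (αR,βS)-epoxide 17, then the same Lewis acid loosens the benzylic Cβ–O bond (stabilised by the 2,4-dialkoxyaryl ring) and the neighbouring 2'-OH attacks Cβ 6-endo from the back, so C3 keeps the Cα configuration (R) and C2 forms with inversion (R, 2,3-trans, which is also the diequatorial thermodynamic outcome if the opening is loose); the peroxide is nucleophilic, so the trisubstituted cyclohexene is untouched, and the neutral medium avoids the flavonol over-oxidation and C3 epimerisation seen in alkali; the closest known reaction types are the Sc(OTf)3/N,N'-dioxide-catalysed H2O2 epoxidation of simple chalcones lacking a free 2'-OH and the racemic alkaline Algar–Flynn–Oyamada reaction.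

Step 9
Reactants: 18 hexa-MOM guangsangon K
Product: 19 guangsangon K
Conditions: HCl (1.25 M in MeOH), MeOH/THF 4:1, 40 °C, 5 h, Ar; reversed-phase purification
Reagents that add atoms: none
Why: Acid-catalysed acetal exchange removes all six phenolic MOM groups as in known dihydroflavonol syntheses; no stereocentre is touched (2,3-trans is the stable ring C arrangement, C3 does not enolise in dilute acid), and the hydrogen-bonded aryl ketone and the trisubstituted alkene are too unreactive to ketalise or cyclise at this acidity.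

## Compound list

1 | 2,4-dihydroxyacetophenone | CC(=O)c1ccc(O)cc1O | starting material
2 | 1-[2-hydroxy-4-(methoxymethoxy)phenyl]ethanone | CC(=O)c1ccc(OCOC)cc1O | intermediate
3 | 2,4-dihydroxybenzaldehyde | O=Cc1ccc(O)cc1O | starting material
4 | 2,4-bis(methoxymethoxy)benzaldehyde | COCOc1ccc(C=O)c(OCOC)c1 | intermediate
5 | (E)-3-[2,4-bis(methoxymethoxy)phenyl]-1-[2-hydroxy-4-(methoxymethoxy)phenyl]prop-2-en-1-one (dienophile) | COCOc1ccc(C(=O)/C=C/c2ccc(OCOC)cc2OCOC)c(O)c1 | intermediate
6 | 3-methylbut-2-enal (prenal) | CC(C)=CC=O | starting material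
7 | lithium amino alkoxide from 4 and lithium 4-methylpiperazin-1-ide (not isolated, racemic) | COCOc1ccc(C(O[Li])N2CCN(C)CC2)c(OCOC)c1 | intermediate
8 | 3-lithio amino alkoxide (not isolated) | COCOc1ccc(C(O[Li])N2CCN(C)CC2)c(OCOC)c1[Li] | intermediate
9 | dilithium dialkoxide from 8 and 6 (not isolated) | COCOc1ccc(C(O[Li])N2CCN(C)CC2)c(OCOC)c1C(O[Li])C=C(C)C | intermediate
10 | 3-(1-hydroxy-3-methylbut-2-en-1-yl)-2,4-bis(methoxymethoxy)benzaldehyde (racemic) | CC(C)=CC(O)c1c(OCOC)ccc(C=O)c1OCOC | intermediate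
11 | methanesulfonate of 10 (not isolated) | CC(C)=CC(OS(C)(=O)=O)c1c(OCOC)ccc(C=O)c1OCOC | intermediate
12 | 2,4-bis(methoxymethoxy)-3-[(1E)-3-methylbuta-1,3-dien-1-yl]benzaldehyde (diene) | C=C(C)/C=C/c1c(OCOC)ccc(C=O)c1OCOC | intermediate
13 | VANOL borate chelate of 5 (not isolated; the axis of VANOL is not expressed in the SMILES) | COCOc1ccc2c(c1)O[B-]1(Oc3c(c(-c4ccccc4)cc4ccccc34)-c3c(O1)c4ccccc4cc3-c3ccccc3)[O+]=C2/C=C/c1ccc(OCOC)cc1OCOC | intermediate
14 | VANOL borate chelate of cycloadduct 15 (not isolated; axis not expressed) | CC1=C[C@@H](c2c(OCOC)ccc(C=O)c2OCOC)[C@H](C2=[O+][B-]3(Oc4c(c(-c5ccccc5)cc5ccccc45)-c4c(O3)c5ccccc5cc4-c4ccccc4)Oc3cc(OCOC)ccc23)[C@@H](c2ccc(OCOC)cc2OCOC)C1 | intermediate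
15 | all-trans (3''R,4''R,5''S) cyclohexenyl benzaldehyde, name as in step 6 | CC1=C[C@@H](c2c(OCOC)ccc(C=O)c2OCOC)[C@H](C(=O)c2ccc(OCOC)cc2O)[C@@H](c2ccc(OCOC)cc2OCOC)C1 | intermediate
16 | cyclohexenyl (E)-2'-hydroxychalcone, name as in step 7 | CC1=C[C@@H](c2c(OCOC)ccc(/C=C/C(=O)c3ccc(OCOC)cc3O)c2OCOC)[C@H](C(=O)c2ccc(OCOC)cc2O)[C@@H](c2ccc(OCOC)cc2OCOC)C1 | intermediate
17 | (αR,βS)-epoxychalcone, i.e. (2R,3S)-oxirane with C2 bearing the aroyl group (not isolated) | CC1=C[C@@H](c2c(OCOC)ccc([C@@H]3O[C@H]3C(=O)c3ccc(OCOC)cc3O)c2OCOC)[C@H](C(=O)c2ccc(OCOC)cc2O)[C@@H](c2ccc(OCOC)cc2OCOC)C1 | intermediate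
18 | hexa-MOM guangsangon K, (2R,3R)-trans ring C, name as in step 8 | CC1=C[C@@H](c2c(OCOC)ccc([C@H]3Oc4cc(OCOC)ccc4C(=O)[C@@H]3O)c2OCOC)[C@H](C(=O)c2ccc(OCOC)cc2O)[C@@H](c2ccc(OCOC)cc2OCOC)C1 | intermediate
19 | guangsangon K, (2R,3R)-2-{3-[(1R,5S,6R)-6-(2,4-dihydroxybenzoyl)-5-(2,4-dihydroxyphenyl)-3-methylcyclohex-2-en-1-yl]-2,4-dihydroxyphenyl}-3,7-dihydroxy-2,3-dihydro-4H-chromen-4-one | CC1=C[C@@H](c2c(O)ccc([C@H]3Oc4cc(O)ccc4C(=O)[C@@H]3O)c2O)[C@H](C(=O)c2ccc(O)cc2O)[C@@H](c2ccc(O)cc2O)C1 | target

## Step count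

Total step count: 9.
Longest linear sequence: 7 (steps 2, 4, 5, 6, 7, 8, 9, from 3 to 19).

## Three steps most likely to fail

**Step 8 (the proposed new cyclisation).**
- Risks: turnover and enantioselectivity with a free chelating phenol are untested. The saturated 2-hydroxyaryl ketone is a second binding site for scandium. The doubly alkoxy-donated enone is a slow acceptor.
- Fallback (known chemistry), from 16 back to the route at 19: both chelated phenols of 16 are capped (MOMCl, NaH, DMF, 0 °C) to give the octa-MOM chalcone F1. Juliá–Colonna epoxidation (poly-L-leucine, urea·H2O2, DBU, THF, rt), the established method for 2'-O-MOM polyoxygenated chalcones, then gives the (αR,βS)-epoxide F2. HCl in MeOH (45 °C) strips all eight MOM groups, and the freed 2'-OH opens the epoxide at the benzylic carbon, giving 19 directly as the 2,3-trans dihydroflavonol.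

**Step 6 (asymmetric exo Diels–Alder).**
- Risks: the exo/endo ratio and ee depend on the ligand and on the substrate pair, and the aldehyde-bearing diene is somewhat deactivated.

**Step 4 (lithiation of the masked aldehyde and addition to prenal).**
- Risks: incomplete or misdirected lithiation (C5 or C6), and enolisation of prenal by the hindered aryllithium.
- Fallback, from 3 back to the route at 12 (it replaces steps 4 and 5 by cross-coupling): iodination of 3 (I2, HIO3, aq EtOH, rt) goes between the two hydroxyls and gives 2,4-dihydroxy-3-iodobenzaldehyde F3. MOMCl/K2CO3 in refluxing acetone gives 3-iodo-2,4-bis(methoxymethoxy)benzaldehyde F4.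
- Hydroboration of 2-methylbut-1-en-3-yne with pinacolborane (Cp2Zr(H)Cl 5 mol%, Et3N, 60 °C) gives the (E)-dienyl pinacol boronate F5. Suzuki–Miyaura coupling of F4 with F5 (Pd(dppf)Cl2, K2CO3, dioxane/H2O, 80 °C) gives 12.

## Further compounds

F1 | step 8 | octa-MOM chalcone (16 with both chelated phenols as MOM ethers) | CC1=C[C@@H](c2c(OCOC)ccc(/C=C/C(=O)c3ccc(OCOC)cc3OCOC)c2OCOC)[C@H](C(=O)c2ccc(OCOC)cc2OCOC)[C@@H](c2ccc(OCOC)cc2OCOC)C1
F2 | step 8 | (αR,βS)-epoxide of F1 | CC1=C[C@@H](c2c(OCOC)ccc([C@@H]3O[C@H]3C(=O)c3ccc(OCOC)cc3OCOC)c2OCOC)[C@H](C(=O)c2ccc(OCOC)cc2OCOC)[C@@H](c2ccc(OCOC)cc2OCOC)C1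
F3 | step 4 | 2,4-dihydroxy-3-iodobenzaldehyde | O=Cc1ccc(O)c(I)c1O
F4 | step 4 | 3-iodo-2,4-bis(methoxymethoxy)benzaldehyde | COCOc1ccc(C=O)c(OCOC)c1I
F5 | step 4 | 4,4,5,5-tetramethyl-2-[(1E)-3-methylbuta-1,3-dien-1-yl]-1,3,2-dioxaborolane | C=C(C)/C=C/B1OC(C)(C)C(C)(C)O1
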